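## Analysis of the target

Target 17 is a 2,3-dihydro-1,4-benzodioxine: a dioxane ring fused to ring B. It carries the syringyl ring A (4-hydroxy-3,5-dimethoxyphenyl) on C7, a hydroxymethyl group (C9) on C8, and an (E)-propenal chain on ring B. The ring oxygen on C7 is called Oa and the ring oxygen on C8 is called Ob. The enal is para to Ob and meta to Oa, so the two oxygens are not interchangeable and a synthesis must decide which oxygen ends up on which carbon. C7 and C8 are the only stereocentres. Both are S, and the aryl and hydroxymethyl groups are trans, which is the thermodynamically preferred arrangement, so the absolute configuration is the harder problem. The sensitive groups are the enal (hydride, nucleophiles, strong base), the electron-rich free phenol, and the C7–Oa bond. That bond is a para-hydroxybenzyl aryl ether and can open to a quinone methide once the ring A phenol is free. The strategy rests on one observation: Oa, C7 (with ring A) and Ob are the atoms of the catechol acetal of syringaldehyde. The target is that five-membered acetal with one extra carbon, C8 bearing C9, inserted into the C7–Ob bond.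

## Retrosynthetic reasoning

**Side chain.** The C(aryl)–C(alkenyl) bond on ring B is cut first, giving aryl triflate 14 and alkenyl boronate 15, with the enal masked as diethyl acetal 16. Cutting here keeps the enal out of every earlier step. It also means that the ring B position para to Ob carries an oxygen substituent throughout the route, which the key step needs as a donor. The forward reaction is a stereoretentive cross-coupling followed by mild acid.

**Oxidation levels and ring A protection.** Alcohol C9 and the free ring A phenol of 14 are traced back to the tert-butyl ester and aryl pivalate of 13. One hydride treatment then performs the ester reduction and the deprotection together. The reduction is placed before the basic coupling because, while the ester is present, C8–H is acidic and sits β to the Oa leaving group; base could open the ring by elimination and erase both centres.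

**Triflate from silyl ether.** Triflate 13 comes from phenol 12, and 12 from silyl ether 11. The oxygen that acts as a donor in the key step is thus converted into the leaving group for the coupling. Both steps are run under non-basic or weakly basic conditions for the reason given above.

**Key disconnection.** In 11 the bonds Ob–C8 and C7–C8 are cut. Removing C8 with its ester contracts the dioxane to the racemic 2-aryl-1,3-benzodioxole 8 and leaves diazo ester 9 as the one-carbon donor. The forward reaction has to put a copper carbene on Ob and then move C7 from Ob to the carbene carbon. That single step closes the six-membered ring, makes two skeletal bonds and sets both stereocentres. The silyloxy group para to Ob is the regiochemical handle. Ring A carries a pivalate rather than the more obvious benzyl ether. A benzyl ether oxygen is more nucleophilic than an acetal oxygen and would offer the carbene a competing ylide with a readily migrating benzyl group. An ester oxygen does neither, and it also removes the need for a late Lewis-acid debenzylation next to the enal.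

**Silyl ether from aldehyde.** Silyl ether 8 comes from phenol 7, and the C–O bond of 7 is traced to the C–CHO bond of aldehyde 5 through formate 6 (aryl migration to a peracid oxygen). A catechol partner with a free third hydroxyl would compete in the acetal-forming alkylation and is air-sensitive under base. Carrying that oxygen as a formyl group avoids both problems at the cost of one step.

**Acetal.** The two C–O bonds of the acetal in 5 are cut to give benzal chloride 3 and catechol 4. Dichloride 3 comes from aldehyde 2, and 2 from syringaldehyde 1 by acylation. The acetal carbon is formed racemic, which is acceptable because the key step is meant to pass through a planar C7.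

## Alternatives that were turned down

**Alternative 1: oxetane by [2+2] photocycloaddition, then ring expansion.**
- Disconnection: Oa–C7 of the dioxane, then C7–C8 and O–C9 of an oxetane.
- Forward key step: irradiation of aldehyde A1 with aryl vinyl ether A2 to give the 2-aryl-3-aryloxyoxetane A3. Release of the ring B phenol then lets Oa open the oxetane at benzylic C7, which forms the dioxane and frees C9–OH.
- For: the Oa/Ob assignment is fixed before the key step because Ob is already bonded to ring B in A2. On this point it is stronger than the chosen route. The expansion is strain-driven and can equilibrate C7 to trans.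
- Against: a triplet aryl aldehyde adding to an achiral enol ether has no element that controls the absolute configuration at C8, so A3 would be racemic. Aryl acetates are prone to photo-Fries rearrangement. An electron-rich aldehyde is a poor Paternò–Büchi partner. Regioisomeric oxetanes are expected. The masked aldehyde on ring B still needs unmasking and a two-carbon homologation.
- Comparison: both routes carry one unprecedented step. The chosen route gives up the built-in regiochemistry but offers a catalyst-controlled path to one enantiomer from an acetal available in five conventional steps.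

**Alternative 2: ring B by alkyne cyclotrimerisation.**
- Disconnection: three C–C bonds of ring B together with the dioxane closure.
- Forward key step: bis-ynol ether A4 (ethynyl ether on Oa, trimethylsilylethynyl ether on Ob, built on a preformed diol with C7 and C8 as in the target) cotrimerises with alkyne A5 under Cp*RuCl(cod) to give benzodioxane A6.
- For: C7 and C8 come from a conventional asymmetric diol synthesis, so absolute and relative configuration are more secure than in the chosen route.
- Against: A4 needs two O-alkynylations of a hindered diol, one at a benzylic position, using strongly basic elimination chemistry, and ynol ethers hydrolyse easily. The position of the acetal in A6 depends only on the steric bias of the silyl group during insertion of A5. A6 then needs desilylation, a two-carbon extension of the aldehyde and two deprotections. An aromatic ring that can be bought is built from scratch.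
- Comparison: stronger on stereochemistry, weaker on step economy and no better on regiocontrol. The chosen route uses ring B as purchased and spends its risk on a single bond-forming event.

**Alternative 3: quinone methide closure by an oxidase.**
- Disconnection: Oa–C7, with C7 at the methylene oxidation level.
- Forward key step: a flavin-dependent 4-alkylphenol oxidase, or Ag2O as a chemical substitute, dehydrogenates phenol A7 (Ob–C8 bond and C8 configuration in place) to the para-quinone methide. Oa adds to C7 to give aldehyde A8.
- For: this is the native reactivity of the compound class. The Oa/Ob assignment is fixed in A7, the trans ring is the thermodynamic product, and no protecting groups are needed. On regiochemistry and probably on trans selectivity it is stronger than the chosen route.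
- Against: these oxidases are tuned to small 4-alkylphenols with one ortho methoxy group. A 2,6-dimethoxyphenol with a bulky aryloxy branch on the neighbouring carbon is outside that range. The quinone methide has a hydrogen on C8 and can tautomerise to the styrene, which would destroy the only preset stereocentre. Ag2O can also oxidise the ring B phenol. A7 needs its own multi-step enantioselective synthesis, and A8 still needs a two-carbon homologation.
- Comparison: the chosen route sets both centres and the ring in one catalytic operation from a racemic acetal, and explores a one-carbon insertion that would apply to catechol acetals in general.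

Key step: step 6

Assumption: the sense of induction of the bisoxazoline in the ylide rearrangement cannot be predicted. The enantiomer of the ligand that delivers (2R,3S)-11 is fixed by the first experiment, and the route is written for it.

## Route

**Step 1**
Reactants: 1 syringaldehyde (4-hydroxy-3,5-dimethoxybenzaldehyde)
Product: 2 4-formyl-2,6-dimethoxyphenyl pivalate
Conditions: t-BuCOCl, Et3N, DMAP (cat.), CH2Cl2, 0 °C to rt
Reagents that add atoms: pivaloyl chloride, CC(C)(C)C(=O)Cl
Why: Acylation of an acidic, hindered phenol under nucleophilic catalysis; the pivalate is chosen because an ester oxygen cannot form a productive oxonium ylide in step 6 and is removed by the hydride of step 9.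

**Step 2**
Reactants: 2 4-formyl-2,6-dimethoxyphenyl pivalate
Product: 3 4-(dichloromethyl)-2,6-dimethoxyphenyl pivalate
Conditions: SOCl2, DMF (cat.), CH2Cl2, 40 °C; volatiles removed, crude used directly
Reagents that add atoms: thionyl chloride, O=S(Cl)Cl
Why: Deoxygenative gem-dichlorination of an aryl aldehyde through chloroiminium (Vilsmeier-type) activation; the acyloxy group tempers ionisation of the benzal chloride so that it can be handled as a crude oil under dry conditions.

**Step 3**
Reactants: 3 4-(dichloromethyl)-2,6-dimethoxyphenyl pivalate; 4 3,4-dihydroxybenzaldehyde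
Product: 5 racemic 4-(5-formyl-1,3-benzodioxol-2-yl)-2,6-dimethoxyphenyl pivalate
Conditions: K2CO3, DMF, 80 °C, Ar
Reagents that add atoms: none
Why: Benzylidene acetal formation by double O-alkylation of a catechol with a benzal chloride: the first substitution gives an α-chloro ether that closes at once by 5-exo-tet attack of the neighbouring phenoxide. With only two vicinal hydroxyls there is no regiochemical choice, and the acetal carbon is formed racemic, which is what step 6 requires.

**Step 4**
Reactants: 5 racemic 4-(5-formyl-1,3-benzodioxol-2-yl)-2,6-dimethoxyphenyl pivalate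
Product: 7 racemic 4-(5-hydroxy-1,3-benzodioxol-2-yl)-2,6-dimethoxyphenyl pivalate, via aryl formate 6 (not isolated)
Conditions: mCPBA, CH2Cl2, 0 °C to rt; then MeOH, Et3N (cat.), rt
Reagents that add atoms: 3-chloroperbenzoic acid, OOC(=O)c1cccc(Cl)c1
Why: Baeyer–Villiger (Dakin-type) oxidation of a 3,4-dioxygenated benzaldehyde, in which the electron-rich aryl group migrates in preference to hydrogen, as in the conversion of piperonal into sesamol. The formate is far more labile than the hindered pivalate and is removed by mild methanolysis.

**Step 5**
Reactants: 7 racemic 4-(5-hydroxy-1,3-benzodioxol-2-yl)-2,6-dimethoxyphenyl pivalate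
Product: 8 racemic 2,6-dimethoxy-4-[5-(triisopropylsilyloxy)-1,3-benzodioxol-2-yl]phenyl pivalate
Conditions: i-Pr3SiCl, imidazole, DMF, rt
Reagents that add atoms: chlorotriisopropylsilane, CC(C)[Si](Cl)(C(C)C)C(C)C
Why: Standard silylation of a phenol; the silyloxy group is the para donor meant to steer the carbene to Ob, and its bulk keeps its own oxygen out of ylide formation.

**Step 6**
Reactants: 8 racemic 2,6-dimethoxy-4-[5-(triisopropylsilyloxy)-1,3-benzodioxol-2-yl]phenyl pivalate; 9 tert-butyl diazoacetate
Product: 11 tert-butyl (2R,3S)-3-[3,5-dimethoxy-4-(pivaloyloxy)phenyl]-6-(triisopropylsilyloxy)-2,3-dihydro-1,4-benzodioxine-2-carboxylate, via oxonium ylide 10 (not isolated)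
Conditions: (CuOTf)2·C6H6 (5 mol % Cu), 2,2'-(propane-2,2-diyl)bis(4-tert-butyl-4,5-dihydro-1,3-oxazole) (6 mol %, the one antipode that gives 11), 4 Å MS, CH2Cl2, 25 °C; 9 (3 equiv) added over 12 h by syringe pump
Reagents that add atoms: none
Why: Proposed new method: the carbene formed from 9 on the monovalent copper bisoxazoline complex is attacked by Ob of 8 to give the copper-associated oxonium ylide 10; the weakened C7–Ob bond then breaks to an Oa-stabilised benzylic oxocarbenium ion (or radical) at C7 paired with the copper enolate at C8, and C–C recombination forms C7–C8, a net [1,2]-Stevens shift that inserts C8 into the acetal. The closest known reaction types are the Rh2(OAc)4-catalysed expansion of 2-aryl-1,3-dioxolanes to 1,4-dioxanes with diazo esters and the enantioselective copper-catalysed expansion of oxetanes to tetrahydrofurans; the transfer to a 1,3-benzodioxole, whose oxygens are both aryl ether oxygens, is new. The six-membered ring closes by 6-endo-trig attack of the exocyclic copper enolate (enolexo) on the C7=Oa oxocarbenium ion, the two ends being held together through ring B. C8 is set by the face of the ligand-bound enolate that is open to C7. C7 is set relative to C8 by the preference for the aryl and tert-butoxycarbonyl groups to be trans in the chair-like recombination; because C7 is planar in the intermediate, both enantiomers of 8 should converge on one product, provided rotation about the Oa–aryl bond is faster than recombination. The step needs attack at Ob rather than Oa: the para silyloxy donor raises the electron density at Ob, and the triisopropylsilyl group is closer to Oa. It needs O-attack rather than cyclopropanation of electron-rich ring B, which the copper carbene, the bulky ester and slow addition favour. It needs no competing ylide with a mobile group, which is why ring A carries a pivalate and not a benzyl ether.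

**Step 7**
Reactants: 11 tert-butyl (2R,3S)-3-[3,5-dimethoxy-4-(pivaloyloxy)phenyl]-6-(triisopropylsilyloxy)-2,3-dihydro-1,4-benzodioxine-2-carboxylate
Product: 12 tert-butyl (2R,3S)-3-[3,5-dimethoxy-4-(pivaloyloxy)phenyl]-6-hydroxy-2,3-dihydro-1,4-benzodioxine-2-carboxylate
Conditions: Bu4NF, AcOH, THF, 0 °C
Reagents that add atoms: none
Why: Fluoride cleavage of an aryl silyl ether; acetic acid keeps the medium non-basic so that C8–H (α to the ester, β to the Oa leaving group) is not removed, which would open the ring by E1cB and erase both centres. The pivalate is untouched.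

**Step 8**
Reactants: 12 tert-butyl (2R,3S)-3-[3,5-dimethoxy-4-(pivaloyloxy)phenyl]-6-hydroxy-2,3-dihydro-1,4-benzodioxine-2-carboxylate
Product: 13 tert-butyl (2R,3S)-3-[3,5-dimethoxy-4-(pivaloyloxy)phenyl]-6-(trifluoromethylsulfonyloxy)-2,3-dihydro-1,4-benzodioxine-2-carboxylate
Conditions: Tf2O, pyridine, CH2Cl2, −78 to 0 °C
Reagents that add atoms: trifluoromethanesulfonic anhydride, O=S(=O)(OS(=O)(=O)C(F)(F)F)C(F)(F)F
Why: O-Sulfonylation of the only free hydroxyl in the molecule; since no aliphatic alcohol is present yet, the fast anhydride can be used with a weak base at low temperature, again sparing the base-sensitive C8 centre.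

**Step 9**
Reactants: 13 tert-butyl (2R,3S)-3-[3,5-dimethoxy-4-(pivaloyloxy)phenyl]-6-(trifluoromethylsulfonyloxy)-2,3-dihydro-1,4-benzodioxine-2-carboxylate
Product: 14 (2S,3S)-3-(4-hydroxy-3,5-dimethoxyphenyl)-2-(hydroxymethyl)-2,3-dihydro-1,4-benzodioxin-6-yl trifluoromethanesulfonate
Conditions: i-Bu2AlH (6 equiv), CH2Cl2, −78 to 0 °C; aq. Rochelle salt
Reagents that add atoms: none
Why: Hydride reduction of the tert-butyl ester to the primary alcohol C9 and reductive cleavage of the aryl pivalate in one operation; aryl triflates tolerate i-Bu2AlH at low temperature. Removing the ester ends the base sensitivity of C8 before the basic coupling; the descriptor at C8 changes from R to S only because the priorities change.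

**Step 10**
Reactants: 14 (2S,3S)-3-(4-hydroxy-3,5-dimethoxyphenyl)-2-(hydroxymethyl)-2,3-dihydro-1,4-benzodioxin-6-yl trifluoromethanesulfonate; 15 2-[(E)-3,3-diethoxyprop-1-en-1-yl]-4,4,5,5-tetramethyl-1,3,2-dioxaborolane
Product: 17 target (2E)-3-[(2S,3S)-3-(4-hydroxy-3,5-dimethoxyphenyl)-2-(hydroxymethyl)-2,3-dihydro-1,4-benzodioxin-6-yl]prop-2-enal, via diethyl acetal 16 (not isolated)
Conditions: PdCl2(dppf) (5 mol %), K3PO4, THF/H2O, 60 °C; then 1 M HCl, THF, rt
Reagents that add atoms: water, O
Why: Suzuki–Miyaura coupling of an aryl triflate with an (E)-alkenyl pinacol boronate, stereoretentive at the alkene, followed by acid hydrolysis of the allylic diethyl acetal to the conjugated E-enal. The free phenol and alcohol are tolerated with extra base; if C7 opens reversibly through the para-quinone methide it should reclose to the favoured trans isomer, because C8 is fixed.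

## Compound list

1 | syringaldehyde (4-hydroxy-3,5-dimethoxybenzaldehyde) | COc1cc(C=O)cc(OC)c1O | starting material
2 | 4-formyl-2,6-dimethoxyphenyl pivalate | COc1cc(C=O)cc(OC)c1OC(=O)C(C)(C)C | intermediate
3 | 4-(dichloromethyl)-2,6-dimethoxyphenyl pivalate | COc1cc(C(Cl)Cl)cc(OC)c1OC(=O)C(C)(C)C | intermediate
4 | 3,4-dihydroxybenzaldehyde | O=Cc1ccc(O)c(O)c1 | starting material
5 | racemic 4-(5-formyl-1,3-benzodioxol-2-yl)-2,6-dimethoxyphenyl pivalate | COc1cc(C2Oc3ccc(C=O)cc3O2)cc(OC)c1OC(=O)C(C)(C)C | intermediate
6 | racemic 4-[5-(formyloxy)-1,3-benzodioxol-2-yl]-2,6-dimethoxyphenyl pivalate (not isolated) | COc1cc(C2Oc3ccc(OC=O)cc3O2)cc(OC)c1OC(=O)C(C)(C)C | intermediate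
7 | racemic 4-(5-hydroxy-1,3-benzodioxol-2-yl)-2,6-dimethoxyphenyl pivalate | COc1cc(C2Oc3ccc(O)cc3O2)cc(OC)c1OC(=O)C(C)(C)C | intermediate
8 | racemic 2,6-dimethoxy-4-[5-(triisopropylsilyloxy)-1,3-benzodioxol-2-yl]phenyl pivalate (precursor of the key step) | COc1cc(C2Oc3ccc(O[Si](C(C)C)(C(C)C)C(C)C)cc3O2)cc(OC)c1OC(=O)C(C)(C)C | intermediate
9 | tert-butyl diazoacetate | [N-]=[N+]=CC(=O)OC(C)(C)C | starting material
10 | oxonium ylide at Ob of 8, drawn without copper (not isolated) | COc1cc(C2[O+]([CH-]C(=O)OC(C)(C)C)c3ccc(O[Si](C(C)C)(C(C)C)C(C)C)cc3O2)cc(OC)c1OC(=O)C(C)(C)C | intermediate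
11 | tert-butyl (2R,3S)-3-[3,5-dimethoxy-4-(pivaloyloxy)phenyl]-6-(triisopropylsilyloxy)-2,3-dihydro-1,4-benzodioxine-2-carboxylate (product of the key step) | COc1cc([C@@H]2Oc3cc(O[Si](C(C)C)(C(C)C)C(C)C)ccc3O[C@H]2C(=O)OC(C)(C)C)cc(OC)c1OC(=O)C(C)(C)C | intermediate
12 | tert-butyl (2R,3S)-3-[3,5-dimethoxy-4-(pivaloyloxy)phenyl]-6-hydroxy-2,3-dihydro-1,4-benzodioxine-2-carboxylate | COc1cc([C@@H]2Oc3cc(O)ccc3O[C@H]2C(=O)OC(C)(C)C)cc(OC)c1OC(=O)C(C)(C)C | intermediate
13 | tert-butyl (2R,3S)-3-[3,5-dimethoxy-4-(pivaloyloxy)phenyl]-6-(trifluoromethylsulfonyloxy)-2,3-dihydro-1,4-benzodioxine-2-carboxylate | COc1cc([C@@H]2Oc3cc(OS(=O)(=O)C(F)(F)F)ccc3O[C@H]2C(=O)OC(C)(C)C)cc(OC)c1OC(=O)C(C)(C)C | intermediate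
14 | (2S,3S)-3-(4-hydroxy-3,5-dimethoxyphenyl)-2-(hydroxymethyl)-2,3-dihydro-1,4-benzodioxin-6-yl trifluoromethanesulfonate | COc1cc([C@@H]2Oc3cc(OS(=O)(=O)C(F)(F)F)ccc3O[C@H]2CO)cc(OC)c1O | intermediate
15 | 2-[(E)-3,3-diethoxyprop-1-en-1-yl]-4,4,5,5-tetramethyl-1,3,2-dioxaborolane | CCOC(OCC)/C=C/B1OC(C)(C)C(C)(C)O1 | starting material
16 | 4-[(2S,3S)-7-[(E)-3,3-diethoxyprop-1-en-1-yl]-3-(hydroxymethyl)-2,3-dihydro-1,4-benzodioxin-2-yl]-2,6-dimethoxyphenol (not isolated) | COc1cc([C@@H]2Oc3cc(/C=C/C(OCC)OCC)ccc3O[C@H]2CO)cc(OC)c1O | intermediate
17 | (2E)-3-[(2S,3S)-3-(4-hydroxy-3,5-dimethoxyphenyl)-2-(hydroxymethyl)-2,3-dihydro-1,4-benzodioxin-6-yl]prop-2-enal | COc1cc([C@@H]2Oc3cc(/C=C/C=O)ccc3O[C@H]2CO)cc(OC)c1O | target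

## Step count and least certain steps

Total: 10 steps. Longest linear sequence: 10 steps from 1. Compounds 4, 9 and 15 are purchased.

**Step 6 (carries the label; the main risk of the route).** Three things may go wrong.
- Carbene consumption: aryl acetal oxygens are weak nucleophiles, so the carbene may instead cyclopropanate or alkylate electron-rich ring B, insert at the acetal C–H, or dimerise.
- Regiochemistry: ylide formation at Oa would expand the ring on the wrong side. The same happens if ylide formation is reversible and the Oa ylide fragments faster, since its oxocarbenium ion would be stabilised by the more electron-rich Ob.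
- Stereochemistry: if C7 migrates within a tight pair with retention, or copper leaves the ylide before C–C bond formation, the racemic acetal does not converge and the ligand cannot set the centres. Poor facial selectivity at recombination would give the same result. A partial remedy inside the route exists if only C8 is controlled: after step 9 the free ring A phenol allows base-induced equilibration of C7 to trans through the quinone methide.

Fallback by known chemistry, setting out from 2 and returning at 16:
- The dibutylboron enolate (Bu2BOTf, i-Pr2NEt, CH2Cl2, −78 °C) of (4R)-4-benzyl-3-{[4-bromo-2-(methoxymethoxy)phenoxy]acetyl}-1,3-oxazolidin-2-one F1 is used. F1 is assembled beforehand from the auxiliary, bromoacetyl bromide and the mono(methoxymethyl) ether of 4-bromocatechol.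
- Evans syn-aldol addition of this enolate to 2 gives (4R)-4-benzyl-3-{(2R,3S)-2-[4-bromo-2-(methoxymethoxy)phenoxy]-3-[3,5-dimethoxy-4-(pivaloyloxy)phenyl]-3-hydroxypropanoyl}-1,3-oxazolidin-2-one F2, with C8 set by the auxiliary.
- LiBH4 in THF/MeOH removes the auxiliary and the pivalate to give (1S,2S)-2-[4-bromo-2-(methoxymethoxy)phenoxy]-1-(4-hydroxy-3,5-dimethoxyphenyl)propane-1,3-diol F3.
- Trifluoroacetic acid in CH2Cl2 removes the methoxymethyl group and ionises the benzylic alcohol. The freed phenol Oa captures C7 to give the thermodynamically preferred trans ring, 4-[(2S,3S)-7-bromo-3-(hydroxymethyl)-2,3-dihydro-1,4-benzodioxin-2-yl]-2,6-dimethoxyphenol F4, with C8 untouched.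
- F4 couples with 15 under the palladium conditions of step 10 (bromide in place of triflate) to give 16, which the acid stage of step 10 converts into 17.

**Step 3.** Adventitious water may hydrolyse the dichloride back to the aldehyde, the catecholate may take the acyl group from the pivalate, or intermolecular acetal formation may compete with ring closure. Fallback from 2, returning at 5: switch from alkylation under base to acid-catalysed acetal exchange. Aldehyde 2 is converted with HC(OMe)3 and catalytic TsOH in MeOH into 4-(dimethoxymethyl)-2,6-dimethoxyphenyl pivalate F5. F5 is exchanged with 4 under catalytic camphorsulfonic acid in toluene with distillation of methanol to give 5.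

**Step 9.** Hydride may attack the triflate at sulfur and remove the coupling handle, or the hindered pivalate may be cleaved incompletely. Fallback from 13, returning at 16: couple before reducing. Triflate 13 and 15 (PdCl2(dppf), CsF, anhydrous dioxane, 80 °C, to limit base contact with C8–H) give tert-butyl (2R,3S)-6-[(E)-3,3-diethoxyprop-1-en-1-yl]-3-[3,5-dimethoxy-4-(pivaloyloxy)phenyl]-2,3-dihydro-1,4-benzodioxine-2-carboxylate F6. LiAlH4 in THF at 0 °C then reduces the ester and cleaves the pivalate, with no triflate present, to give 16.

**Step 10.** Under warm aqueous base the para-hydroxybenzyl aryl ether may open through the quinone methide and be trapped by water, the triflate may hydrolyse, or the boronate may protodeboronate. Fallback from 14, returning at 16: a base-free Stille coupling with (E)-tributyl(3,3-diethoxyprop-1-en-1-yl)stannane, Pd(PPh3)4 and LiCl in dioxane at 80 °C, which needs neither water nor base. It makes no new compound (F0).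

## Further compounds

F1 | step 6 | (4R)-4-benzyl-3-{[4-bromo-2-(methoxymethoxy)phenoxy]acetyl}-1,3-oxazolidin-2-one | COCOc1cc(Br)ccc1OCC(=O)N1[C@H](Cc2ccccc2)COC1=O
F2 | step 6 | (4R)-4-benzyl-3-{(2R,3S)-2-[4-bromo-2-(methoxymethoxy)phenoxy]-3-[3,5-dimethoxy-4-(pivaloyloxy)phenyl]-3-hydroxypropanoyl}-1,3-oxazolidin-2-one | COCOc1cc(Br)ccc1O[C@H]([C@@H](O)c1cc(OC)c(OC(=O)C(C)(C)C)c(OC)c1)C(=O)N1[C@H](Cc2ccccc2)COC1=O
F3 | step 6 | (1S,2S)-2-[4-bromo-2-(methoxymethoxy)phenoxy]-1-(4-hydroxy-3,5-dimethoxyphenyl)propane-1,3-diol | COCOc1cc(Br)ccc1O[C@H]([C@@H](O)c1cc(OC)c(O)c(OC)c1)CO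
F4 | step 6 | 4-[(2S,3S)-7-bromo-3-(hydroxymethyl)-2,3-dihydro-1,4-benzodioxin-2-yl]-2,6-dimethoxyphenol | COc1cc([C@@H]2Oc3cc(Br)ccc3O[C@H]2CO)cc(OC)c1O
F5 | step 3 | 4-(dimethoxymethyl)-2,6-dimethoxyphenyl pivalate | COc1cc(C(OC)OC)cc(OC)c1OC(=O)C(C)(C)C
F6 | step 9 | tert-butyl (2R,3S)-6-[(E)-3,3-diethoxyprop-1-en-1-yl]-3-[3,5-dimethoxy-4-(pivaloyloxy)phenyl]-2,3-dihydro-1,4-benzodioxine-2-carboxylate | COc1cc([C@@H]2Oc3cc(/C=C/C(OCC)OCC)ccc3O[C@H]2C(=O)OC(C)(C)C)cc(OC)c1OC(=O)C(C)(C)C
F0 | step 10 | none | none
A1 | alternative 1 | 4-formyl-2,6-dimethoxyphenyl acetate | COc1cc(C=O)cc(OC)c1OC(C)=O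
A2 | alternative 1 | 5-(1,3-dioxolan-2-yl)-2-(vinyloxy)phenyl acetate | C=COc1ccc(C2OCCO2)cc1OC(C)=O
A3 | alternative 1 | 4-{3-[2-acetoxy-4-(1,3-dioxolan-2-yl)phenoxy]oxetan-2-yl}-2,6-dimethoxyphenyl acetate (C8 as in the target, C7 either epimer) | COc1cc(C2OC[C@@H]2Oc3ccc(C4OCCO4)cc3OC(C)=O)cc(OC)c1OC(C)=O
A4 | alternative 2 | bis-ynol ether of the C7/C8 diol: ethynyl ether on Oa, (trimethylsilyl)ethynyl ether on Ob, C9 as tert-butyldimethylsilyl ether, ring A as benzyl ether, C7 and C8 as in the target | COc1cc([C@H](OC#C)[C@H](CO[Si](C)(C)C(C)(C)C)OC#C[Si](C)(C)C)cc(OC)c1OCc1ccccc1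
A5 | alternative 2 | 3,3-diethoxyprop-1-yne | C#CC(OCC)OCC
A6 | alternative 2 | tert-butyl{[(2S,3S)-3-[4-(benzyloxy)-3,5-dimethoxyphenyl]-6-(diethoxymethyl)-8-(trimethylsilyl)-2,3-dihydro-1,4-benzodioxin-2-yl]methoxy}dimethylsilane | COc1cc([C@@H]2Oc3cc(C(OCC)OCC)cc([Si](C)(C)C)c3O[C@H]2CO[Si](C)(C)C(C)(C)C)cc(OC)c1OCc1ccccc1
A7 | alternative 3 | 3-hydroxy-4-{[(2R)-1-hydroxy-3-(4-hydroxy-3,5-dimethoxyphenyl)propan-2-yl]oxy}benzaldehyde | COc1cc(C[C@H](CO)Oc2ccc(C=O)cc2O)cc(OC)c1O
A8 | alternative 3 | (2S,3S)-3-(4-hydroxy-3,5-dimethoxyphenyl)-2-(hydroxymethyl)-2,3-dihydro-1,4-benzodioxine-6-carbaldehyde | COc1cc([C@@H]2Oc3cc(C=O)ccc3O[C@H]2CO)cc(OC)c1O
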